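## The problem

- The target is a laurane-type bromophenol. A phenol ring (OH on C1, Br on C4 para to OH, CH3 on C5) carries at C2 a cyclopentane. The cyclopentane locants used below are C1 (quaternary: aryl, CH3), C2 (tertiary: H, CH3), C3 (exocyclic =CHBr), C4 and C5 (CH2).
- Read from the SMILES, the configuration is (1R,2R,3Z): the C2 methyl group is cis to the aryl group, and the vinylic bromine points toward C2.
- Both relations are contra-steric. A methyl group cis to the aryl group on the neighbouring carbon is the less stable arrangement and would epimerize if C3 were ever a ketone. Bromine syn to the branched C2 is the more crowded alkene isomer, which a Wittig-type bromomethylenation does not favour.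
- C1 is an all-carbon benzylic quaternary stereocentre that must be made as one enantiomer. It is the only centre that can control C2, yet in a ring-forming C–C bond formation at C2 the bulky aryl group normally ends up trans to the new substituent, which is the wrong isomer.
- The free phenol ortho to C1 captures a cation or halonium ion at C3 to give a bridged ether. The aryl and vinyl bromides do not survive alkyllithium or low-valent metal reagents, so both bromines must come last.
- The feature that makes the key step possible: CH3–C2(H)–C3(=CH–) is the doubly reduced form of a vinyl group on C1 and an alkyne on C4, joined at C2–C3, so the ring is a reduced 1,6-enyne. The phenolic oxygen lies on the path O–C(ar)–C(ar)–C1–C2–CH3, so a metal on the future C2 methyl carbon can be held by that oxygen in a seven-membered chelate only when that carbon is cis to the aryl group.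

## Retrosynthesis

**22 ⇒ 21 (aryl C–Br).** The aryl bromine is removed first. The site is para to OH in a 2,5-dialkylphenol, the pattern in which electrophilic bromination is reliably para-selective. An aryl bromide would not survive the organometallic steps, so it is placed last. The forward step only has to leave the deactivated bromoalkene alone.

**21 ⇒ 19 ⇒ 18 (vinyl C–Br, by way of C–Si).** The vinylic bromine is traced back to a trimethylsilyl group on the same carbon but on the other side of the double bond, in the (E)-vinylsilane 18. Bromine addition followed by anti elimination replaces silicon with inversion, which turns a geometry set by ring formation into the crowded (Z)-bromide. Olefination of a C3 ketone was rejected because it would expose C2 to epimerization and give the wrong alkene isomer. The forward reaction needs anti addition and anti elimination through dibromide 20, with the phenol masked as acetate 19 so that the oxygen cannot attack C3.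

**18 ⇒ 14 (key disconnection: C2–C3 ring bond, the C–H bond of the C2 methyl group, the vinylic C–H bond).** Cutting C2–C3 and removing two hydrogens opens the ring to enyne 14. This precursor is acyclic, has one stereocentre, no ring and no alkene geometry. The forward reaction is a reductive enyne cyclization on titanium by way of aryloxide 16 and titanacycle 17. The syn addition across the alkyne fixes silicon cis to C4, and the Ti–O bond to the phenoxide is asked to deliver the metal-bearing CH2 cis to the aryl group. Cuts at C1–C2 or C1–aryl would have to build the quaternary centre during ring closure and offer no handle on the alkene geometry.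

**14 ⇒ 13 ⇒ 10 (C1–vinyl bond).** The vinyl group is traced to a tertiary boronic ester 10 by a stereoretentive boron-to-vinyl exchange (Zweifel olefination). The phenol is carried as the MOM ether 13, because the next step back uses an alkyllithium. The forward step needs complete retention at the migrating tertiary carbon.

**10 ⇒ 7 + 5 (C1–C5 bond).** The quaternary carbon is cut between C1 and the CH2CH2–alkyne arm. This gives a secondary benzylic carbamate 7 and the primary boronic ester 5, joined by lithiation–borylation through 8 and 9. Here the configuration of an easily made secondary carbinol is transferred to the quaternary centre. Catalytic asymmetric conjugate addition or allylic substitution with an ortho-substituted aryl group is less dependable for this centre.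

**7 ⇒ 6 ⇒ 2 ⇒ 1, and 5 ⇒ 4 ⇒ 3.** Carbamate 7 comes from the (R)-carbinol 6, made by catalytic asymmetric reduction of ketone 2, the MOM ether of commercial hydroxyacetophenone 1. Boronic ester 5 comes from commercial bromide 3 through Grignard reagent 4.

## Roads not taken

**Alternative 1:** the most obvious plan cuts the exocyclic C3=CHBr bond.
- Forward: catalytic asymmetric conjugate arylation of 3-methylcyclopent-2-en-1-one A1 to the 3-aryl-3-methylcyclopentanone A2, α-methylation to ketone A3, then Wittig bromomethylenation.
- Why the chosen plan is better: ortho-substituted aryl nucleophiles are poor partners in quaternary-centre-forming conjugate additions. Alkylation of the enolate of A2 places the methyl group trans to the aryl group. Even if the cis isomer A3 were obtained, C2 is α to the carbonyl and would drift to the more stable trans isomer under the basic olefination. The ylide also prefers to place bromine away from the branched C2, giving mainly the (E)-bromide. Three selectivity problems are left open; the chosen route answers each by mechanism.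

**Alternative 2:** cut C1–C2 by a [3,3] shift.
- Forward: Ireland–Claisen rearrangement of the propanoate A4 through a chair transition state gives acid A5 with both stereocentres set relative to each other. The derived pentenal is then closed by rhodium-catalysed hydroacylation to the same ketone A3.
- Why the chosen plan is better: the relative configuration is well controlled, but the absolute configuration needs a stoichiometric chiral boron reagent. The route also ends in A3, with its epimerizable C2 and the unsolved bromoalkene geometry, and it is several steps longer than the enyne route.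

**Alternative 3:** cut the aryl–C1 bond by an aromatic Claisen rearrangement.
- Forward: thermal ortho-Claisen rearrangement of the aryl allyl ether A6 would give the enyne phenol A7, the racemate of 14, in two steps.
- Why the chosen plan is better: this is by far the shortest run-up to the key step, but there is no general catalytic enantioselective ortho-Claisen rearrangement of simple aryl allyl ethers. The product would be racemic, and γ,γ-disubstituted allyl ethers at the temperatures needed also give abnormal-Claisen and coumaran by-products. The chosen route builds the same carbon as a single enantiomer from a carbinol made by a dependable asymmetric reduction.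

Key step: step 8

## Route

Remark: boronic ester 5 is assumed not to be purchasable and is made in one step; compounds 1 and 3 are commercial.

Step 1
Reactants: 1 1-(2-hydroxy-4-methylphenyl)ethan-1-one
Product: 2 1-[2-(methoxymethoxy)-4-methylphenyl]ethan-1-one
Conditions: MOMCl, iPr2NEt, CH2Cl2, 0 °C to rt
Reagents that add atoms: chloromethyl methyl ether, COCCl
Why: O-alkylation of the phenol to the MOM acetal; this ether withstands s-BuLi and, unlike a silyl ether, cannot migrate to the benzylic anion of step 5.

Step 2
Reactants: 3 (4-bromobut-1-yn-1-yl)trimethylsilane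
Product: 5 trimethyl[4-(4,4,5,5-tetramethyl-1,3,2-dioxaborolan-2-yl)but-1-yn-1-yl]silane, via Grignard reagent 4 (not isolated)
Conditions: Mg, THF, rt; iPrOBpin, −78 °C to rt
Reagents that add atoms: 2-isopropoxy-4,4,5,5-tetramethyl-1,3,2-dioxaborolane, CC(C)OB1OC(C)(C)C(C)(C)O1
Why: Grignard formation and borylation with an alkoxyboronate; the silyl cap protects the alkyne C–H from the Grignard reagent.

Step 3
Reactants: 2 1-[2-(methoxymethoxy)-4-methylphenyl]ethan-1-one
Product: 6 (1R)-1-[2-(methoxymethoxy)-4-methylphenyl]ethan-1-ol
Conditions: (S)-Me-CBS [(S)-1-methyl-3,3-diphenyltetrahydro-1H,3H-pyrrolo[1,2-c][1,3,2]oxazaborole] (10 mol%), BH3·SMe2, THF, −20 °C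
Reagents that add atoms: none
Why: Corey–Bakshi–Shibata reduction of an aryl methyl ketone; with the (S)-catalyst and aryl as the large group, hydride should add to the Si face and give the (R)-carbinol.

Step 4
Reactants: 6 (1R)-1-[2-(methoxymethoxy)-4-methylphenyl]ethan-1-ol
Product: 7 (1R)-1-[2-(methoxymethoxy)-4-methylphenyl]ethyl N,N-di(propan-2-yl)carbamate
Conditions: iPr2NCOCl, Et3N, CH2Cl2, reflux
Reagents that add atoms: N,N-diisopropylcarbamoyl chloride, CC(C)N(C(C)C)C(Cl)=O
Why: O-carbamoylation; the stereocentre is not touched, and the carbamate is both the directing group and the leaving group for step 5.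

Step 5
Reactants: 7 (1R)-1-[2-(methoxymethoxy)-4-methylphenyl]ethyl N,N-di(propan-2-yl)carbamate and 5 trimethyl[4-(4,4,5,5-tetramethyl-1,3,2-dioxaborolan-2-yl)but-1-yn-1-yl]silane
Product: 10 trimethyl{(5R)-5-[2-(methoxymethoxy)-4-methylphenyl]-5-(4,4,5,5-tetramethyl-1,3,2-dioxaborolan-2-yl)hex-1-yn-1-yl}silane, via lithiated carbamate 8 (not isolated), via boronate complex 9 (not isolated)
Conditions: s-BuLi, Et2O, −78 °C; 5, −78 °C; MgBr2·OEt2, MeOH, −78 °C to rt
Reagents that add atoms: none
Why: Lithiation–borylation of a secondary benzylic carbamate: deprotonation with retention, capture by the boronic ester with retention, then 1,2-metallate shift of the alkyl group anti to the carbamate, so that (R)-7 should give (R)-10. MgBr2/MeOH is added to stop the hindered boronate complex from reverting.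

Step 6
Reactants: 10 trimethyl{(5R)-5-[2-(methoxymethoxy)-4-methylphenyl]-5-(4,4,5,5-tetramethyl-1,3,2-dioxaborolan-2-yl)hex-1-yn-1-yl}silane
Product: 13 trimethyl{(5R)-5-[2-(methoxymethoxy)-4-methylphenyl]-5-methylhept-6-en-1-yn-1-yl}silane, via vinyl boronate complex 11 (not isolated), via iodo boronic ester 12 (not isolated)
Conditions: CH2=CHMgBr, THF, rt; I2, MeOH, −78 °C; NaOMe, MeOH, −78 °C to rt
Reagents that add atoms: vinylmagnesium bromide, C=C[Mg]Br
Why: Zweifel olefination: iodine triggers 1,2-migration of the tertiary carbon from boron to the vinyl group with retention at the migrating carbon, and methoxide causes anti elimination of boron and iodide. The quaternary stereocentre is thus formed with the configuration of 10.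

Step 7
Reactants: 13 trimethyl{(5R)-5-[2-(methoxymethoxy)-4-methylphenyl]-5-methylhept-6-en-1-yn-1-yl}silane
Product: 14 5-methyl-2-[(3R)-3-methyl-7-(trimethylsilyl)hept-1-en-6-yn-3-yl]phenol
Conditions: HCl (3 M aq), MeOH, 40 °C
Reagents that add atoms: none
Why: Acid-catalysed methanolysis of the MOM acetal; a monosubstituted alkene and a silyl-capped alkyne are not protonated under these conditions.

Step 8
Reactants: 14 5-methyl-2-[(3R)-3-methyl-7-(trimethylsilyl)hept-1-en-6-yn-3-yl]phenol
Product: 18 5-methyl-2-[(1R,2R,3E)-1,2-dimethyl-3-[(trimethylsilyl)methylidene]cyclopentyl]phenol, via lithium aryloxide 15 (not isolated), via aryloxytitanium triisopropoxide 16 (not isolated), via titanacycle 17 (not isolated)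
Conditions: n-BuLi, PhMe/Et2O, −78 °C; ClTi(OiPr)3, −78 to 0 °C; c-C5H9MgCl (2.1 equiv), −78 to −30 °C; 1 M HCl (aq), 0 °C
Reagents that add atoms: none
Why: Proposed new method: a phenoxide that stays bound to titanium is asked to direct an intramolecular enyne cyclometalation; the closest known reaction types are the Ti(OiPr)4/2 RMgX-mediated reductive cyclization of 1,6-enynes and the alkoxide-directed titanium-mediated coupling of alkynes with alkenes. Two equivalents of c-C5H9MgCl should convert 16 into a divalent titanium–cyclopentene complex, the silylalkyne displaces cyclopentene to give a titanacyclopropene, and the vinyl group then inserts into its ring-side Ti–C bond. This insertion closes the cyclopentane in the 5-exo-trig mode (bond C2–C3) and at the same time the five-membered titanacyclopentene of 17 (Ti–CH2–C2–C3=C). The new stereocentre C2 is controlled by the Ti–O bond: the metal that ends on the CH2 carbon is tied to the aryl group on C1 through a seven-membered Ti–O–C(ar)–C(ar)–C1–C2–CH2 chelate, which can form only if CH2 and aryl are cis on the ring. Without this tether the bulky aryl group would take the convex position and give the C2 epimer, so overriding that bias is the selectivity the step needs. Syn addition of C2 and Ti across the alkyne fixes Ti cis to C2 and SiMe3 cis to C4, so protonolysis of both Ti–C bonds with retention should give the (E)-vinylsilane and the C2 methyl group. C1 is quaternary and untouched, and the silylalkyne binds divalent titanium faster than the hindered vinyl group, which secures the order of events.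

Step 9
Reactants: 18 5-methyl-2-[(1R,2R,3E)-1,2-dimethyl-3-[(trimethylsilyl)methylidene]cyclopentyl]phenol
Product: 19 5-methyl-2-[(1R,2R,3E)-1,2-dimethyl-3-[(trimethylsilyl)methylidene]cyclopentyl]phenyl acetate
Conditions: Ac2O, pyridine, DMAP (4-(dimethylamino)pyridine, cat.), CH2Cl2, rt
Reagents that add atoms: acetic anhydride, CC(=O)OC(C)=O
Why: O-acylation; the acetate makes the oxygen non-nucleophilic and the ring less reactive, so that in step 10 bromine reacts only at the vinylsilane and the oxygen cannot close a bridged ether onto C3.

Step 10
Reactants: 19 5-methyl-2-[(1R,2R,3E)-1,2-dimethyl-3-[(trimethylsilyl)methylidene]cyclopentyl]phenyl acetate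
Product: 21 2-[(1R,2R,3Z)-3-(bromomethylidene)-1,2-dimethylcyclopentyl]-5-methylphenol, via anti dibromide 20 (not isolated)
Conditions: Br2 (1.05 equiv), CH2Cl2, −78 °C; NaOMe, MeOH, −78 °C to rt
Reagents that add atoms: bromine, BrBr
Why: Bromodesilylation with inversion: the bromonium ion is opened by bromide at C3 (tertiary and β to silicon) to the anti dibromide, and methoxide then removes silicon and the C3 bromide in an anti elimination. Bromine therefore ends on the side opposite to where silicon was, syn to C2, giving the (Z)-bromide. The same methoxide cleaves the aryl acetate.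

Step 11
Reactants: 21 2-[(1R,2R,3Z)-3-(bromomethylidene)-1,2-dimethylcyclopentyl]-5-methylphenol
Product: 22 4-bromo-2-[(1R,2R,3Z)-3-(bromomethylidene)-1,2-dimethylcyclopentyl]-5-methylphenol
Conditions: NBS (1.0 equiv), MeCN, −20 to 0 °C, dark
Reagents that add atoms: N-bromosuccinimide, O=C1CCC(=O)N1Br
Why: Electrophilic aromatic bromination para to the hydroxyl group, the usual site in 2,5-dialkylphenols; the bromine-substituted alkene is deactivated, and the by-product is neutral, so no acid is formed that could cyclize the phenol onto C3.

## Compound list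

1 | 1-(2-hydroxy-4-methylphenyl)ethan-1-one | CC(=O)c1ccc(C)cc1O | starting material
2 | 1-[2-(methoxymethoxy)-4-methylphenyl]ethan-1-one | CC(=O)c1ccc(C)cc1OCOC | intermediate
3 | (4-bromobut-1-yn-1-yl)trimethylsilane | C[Si](C)(C)C#CCCBr | starting material
4 | [4-(trimethylsilyl)but-3-yn-1-yl]magnesium bromide | C[Si](C)(C)C#CCC[Mg]Br | intermediate (not isolated)
5 | trimethyl[4-(4,4,5,5-tetramethyl-1,3,2-dioxaborolan-2-yl)but-1-yn-1-yl]silane | C[Si](C)(C)C#CCCB1OC(C)(C)C(C)(C)O1 | intermediate
6 | (1R)-1-[2-(methoxymethoxy)-4-methylphenyl]ethan-1-ol | C[C@@H](O)c1ccc(C)cc1OCOC | intermediate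
7 | (1R)-1-[2-(methoxymethoxy)-4-methylphenyl]ethyl N,N-di(propan-2-yl)carbamate | C[C@@H](OC(=O)N(C(C)C)C(C)C)c1ccc(C)cc1OCOC | intermediate
8 | (1R)-1-lithio-1-[2-(methoxymethoxy)-4-methylphenyl]ethyl N,N-di(propan-2-yl)carbamate (lithium in the place of the carbinol hydrogen) | C[C@@]([Li])(OC(=O)N(C(C)C)C(C)C)c1ccc(C)cc1OCOC | intermediate (not isolated)
9 | lithium boronate complex of 8 and 5 (boron in the place of lithium, carbamate still on carbon) | C[C@@]([B-]1(CCC#C[Si](C)(C)C)OC(C)(C)C(C)(C)O1)(OC(=O)N(C(C)C)C(C)C)c1ccc(C)cc1OCOC.[Li+] | intermediate (not isolated)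
10 | trimethyl{(5R)-5-[2-(methoxymethoxy)-4-methylphenyl]-5-(4,4,5,5-tetramethyl-1,3,2-dioxaborolan-2-yl)hex-1-yn-1-yl}silane | C[C@](B1OC(C)(C)C(C)(C)O1)(CCC#C[Si](C)(C)C)c1ccc(C)cc1OCOC | intermediate
11 | bromomagnesium vinylboronate complex of 10 | C[C@]([B-]1(C=C)OC(C)(C)C(C)(C)O1)(CCC#C[Si](C)(C)C)c1ccc(C)cc1OCOC.[Mg+2].[Br-] | intermediate (not isolated)
12 | trimethyl{(5R)-7-iodo-5-[2-(methoxymethoxy)-4-methylphenyl]-5-methyl-6-(4,4,5,5-tetramethyl-1,3,2-dioxaborolan-2-yl)hept-1-yn-1-yl}silane (both epimers at C6) | C[C@](C(CI)B1OC(C)(C)C(C)(C)O1)(CCC#C[Si](C)(C)C)c1ccc(C)cc1OCOC | intermediate (not isolated)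
13 | trimethyl{(5R)-5-[2-(methoxymethoxy)-4-methylphenyl]-5-methylhept-6-en-1-yn-1-yl}silane | C[C@](C=C)(CCC#C[Si](C)(C)C)c1ccc(C)cc1OCOC | intermediate
14 | 5-methyl-2-[(3R)-3-methyl-7-(trimethylsilyl)hept-1-en-6-yn-3-yl]phenol | C[C@](C=C)(CCC#C[Si](C)(C)C)c1ccc(C)cc1O | intermediate
15 | lithium 5-methyl-2-[(3R)-3-methyl-7-(trimethylsilyl)hept-1-en-6-yn-3-yl]phenolate | C[C@](C=C)(CCC#C[Si](C)(C)C)c1ccc(C)cc1[O-].[Li+] | intermediate (not isolated)
16 | {5-methyl-2-[(3R)-3-methyl-7-(trimethylsilyl)hept-1-en-6-yn-3-yl]phenoxy}tri(propan-2-yloxy)titanium | C[C@](C=C)(CCC#C[Si](C)(C)C)c1ccc(C)cc1O[Ti](OC(C)C)(OC(C)C)OC(C)C | intermediate (not isolated)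
17 | tricyclic aryloxy(isopropoxy)titanacyclopentene: Ti bonded to the phenoxide oxygen, to the CH2 on C2 (cis to aryl) and to the exocyclic C(SiMe3)= carbon on C3 | CC(C)O[Ti]12Oc3cc(C)ccc3[C@]3(C)CC/C(=C1\[Si](C)(C)C)[C@@H]3C2 | intermediate (not isolated)
18 | 5-methyl-2-[(1R,2R,3E)-1,2-dimethyl-3-[(trimethylsilyl)methylidene]cyclopentyl]phenol | Cc1ccc([C@]2(C)CC/C(=C\[Si](C)(C)C)[C@@H]2C)c(O)c1 | intermediate
19 | 5-methyl-2-[(1R,2R,3E)-1,2-dimethyl-3-[(trimethylsilyl)methylidene]cyclopentyl]phenyl acetate | Cc1ccc([C@]2(C)CC/C(=C\[Si](C)(C)C)[C@@H]2C)c(OC(C)=O)c1 | intermediate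
20 | 2-[(1R,2R)-3-bromo-3-[bromo(trimethylsilyl)methyl]-1,2-dimethylcyclopentyl]-5-methylphenyl acetate (anti adduct, drawn with the ring C–Br trans to the C2 methyl; either anti adduct leads to 21) | Cc1ccc([C@]2(C)CC[C@](Br)([C@@H](Br)[Si](C)(C)C)[C@@H]2C)c(OC(C)=O)c1 | intermediate (not isolated)
21 | 2-[(1R,2R,3Z)-3-(bromomethylidene)-1,2-dimethylcyclopentyl]-5-methylphenol | Cc1ccc([C@]2(C)CC/C(=C/Br)[C@@H]2C)c(O)c1 | intermediate
22 | 4-bromo-2-[(1R,2R,3Z)-3-(bromomethylidene)-1,2-dimethylcyclopentyl]-5-methylphenol | Cc1cc(O)c([C@]2(C)CC/C(=C/Br)[C@@H]2C)cc1Br | target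

## Step count and least certain steps

Total: 11 steps. Longest linear sequence: 10 steps (steps 1 and 3 to 11); step 2 makes the side fragment 5.

**Step 8 (key step, proposed new method).**
- What may go wrong: loss of the aryloxide from titanium when the Grignard reagent is added, since aryloxide is the best leaving group among the ligands. Cyclization would then run on an untethered metal, and the steric bias would place the aryl group on the convex face and give the C2 epimer. Slow insertion of the hindered vinyl group would instead leave the titanacyclopropene to be protonated to the uncyclized alkene.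
- Fallback (known chemistry), from 14 back to 18: Pd(OAc)2/PPh3 in benzene at 60 °C should bring about the Alder-ene-type cycloisomerization of 14. Hydropalladation of the alkyne and 5-exo carbopalladation of the vinyl group are followed by β-hydride elimination of the only hydrogen available, that on C2. The product is the diene 5-methyl-2-[(1R,3E)-1-methyl-2-methylidene-3-[(trimethylsilyl)methylidene]cyclopentyl]phenol F1, with silicon again cis to C4. Diimide (2-nitrobenzenesulfonyl hydrazide, Et3N) then reduces only the 1,1-disubstituted C2=CH2 bond, from the face opposite to the aryl group. The new methyl group ends cis to aryl, and the route is rejoined at 18.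

**Step 5.**
- What may go wrong: incomplete or reversible formation of the boronate complex at the ortho-substituted tertiary benzylic lithium. This would cause loss of enantiopurity by dissociation and recombination, or ring lithiation next to the MOM ether could compete.
- Fallback, from 2 to 13 (it also bypasses step 6): Horner–Wadsworth–Emmons olefination of 2 (triethyl phosphonoacetate, NaH) gives ethyl (2E)-3-[2-(methoxymethoxy)-4-methylphenyl]but-2-enoate F2. Reduction with iBu2AlH gives (2E)-3-[2-(methoxymethoxy)-4-methylphenyl]but-2-en-1-ol F3. NCS/Me2S gives 1-[(2E)-4-chlorobut-2-en-2-yl]-2-(methoxymethoxy)-4-methylbenzene F4. A CuBr·SMe2/chiral phosphoramidite-catalysed SN2' alkylation of F4 with Grignard reagent 4, with the ligand enantiomer chosen for the R product, delivers 13.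

**Step 10.**
- What may go wrong: loss of stereospecificity. If the tertiary β-silyl cation at C3 opens and loses silicon before bromide adds, bromine replaces silicon with retention and the (E)-bromide forms.
- Fallback, from 19 to 21: epoxidation of 19 with mCPBA gives the spiro epoxysilane 5-methyl-2-[(4R,5R)-4,5-dimethyl-2-(trimethylsilyl)-1-oxaspiro[2.4]heptan-5-yl]phenyl acetate F5. Anhydrous HBr in Et2O at −40 °C opens it at the silicon-bearing carbon with inversion to the bromohydrin 2-[(1R,2R)-3-[bromo(trimethylsilyl)methyl]-3-hydroxy-1,2-dimethylcyclopentyl]-5-methylphenyl acetate F6. BF3·OEt2 induces the anti Peterson elimination to 2-[(1R,2R,3Z)-3-(bromomethylidene)-1,2-dimethylcyclopentyl]-5-methylphenyl acetate F7, and K2CO3/MeOH returns 21. The geometry here rests on an SN2 opening and an anti elimination, not on a bromonium ion.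

## Further compounds

F1 | step 8 | 5-methyl-2-[(1R,3E)-1-methyl-2-methylidene-3-[(trimethylsilyl)methylidene]cyclopentyl]phenol | Cc1ccc([C@]2(C)CC/C(=C\[Si](C)(C)C)C2=C)c(O)c1
F2 | step 5 | ethyl (2E)-3-[2-(methoxymethoxy)-4-methylphenyl]but-2-enoate | CCOC(=O)/C=C(\C)c1ccc(C)cc1OCOC
F3 | step 5 | (2E)-3-[2-(methoxymethoxy)-4-methylphenyl]but-2-en-1-ol | OC/C=C(\C)c1ccc(C)cc1OCOC
F4 | step 5 | 1-[(2E)-4-chlorobut-2-en-2-yl]-2-(methoxymethoxy)-4-methylbenzene | ClC/C=C(\C)c1ccc(C)cc1OCOC
F5 | step 10 | 5-methyl-2-[(4R,5R)-4,5-dimethyl-2-(trimethylsilyl)-1-oxaspiro[2.4]heptan-5-yl]phenyl acetate (oxirane oxygen trans to the C4 methyl, SiMe3 cis to the ring CH2) | Cc1ccc([C@]2(C)CC[C@@]3(O[C@@H]3[Si](C)(C)C)[C@@H]2C)c(OC(C)=O)c1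
F6 | step 10 | 2-[(1R,2R)-3-[bromo(trimethylsilyl)methyl]-3-hydroxy-1,2-dimethylcyclopentyl]-5-methylphenyl acetate (hydroxyl trans to the C2 methyl; Br and OH anti) | Cc1ccc([C@]2(C)CC[C@](O)([C@@H](Br)[Si](C)(C)C)[C@@H]2C)c(OC(C)=O)c1
F7 | step 10 | 2-[(1R,2R,3Z)-3-(bromomethylidene)-1,2-dimethylcyclopentyl]-5-methylphenyl acetate | Cc1ccc([C@]2(C)CC/C(=C/Br)[C@@H]2C)c(OC(C)=O)c1
A1 | alternative 1 | 3-methylcyclopent-2-en-1-one | CC1=CC(=O)CC1
A2 | alternative 1 | (3R)-3-[2-(methoxymethoxy)-4-methylphenyl]-3-methylcyclopentan-1-one | Cc1ccc([C@]2(C)CCC(=O)C2)c(OCOC)c1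
A3 | alternative 1 | (2R,3R)-3-[2-(methoxymethoxy)-4-methylphenyl]-2,3-dimethylcyclopentan-1-one | Cc1ccc([C@]2(C)CCC(=O)[C@@H]2C)c(OCOC)c1
A4 | alternative 2 | (2E)-3-[2-(methoxymethoxy)-4-methylphenyl]but-2-en-1-yl propanoate | CCC(=O)OC/C=C(\C)c1ccc(C)cc1OCOC
A5 | alternative 2 | (2R,3R)-3-[2-(methoxymethoxy)-4-methylphenyl]-2,3-dimethylpent-4-enoic acid | Cc1ccc([C@](C)(C=C)[C@@H](C)C(O)=O)c(OCOC)c1
A6 | alternative 3 | 1-methyl-3-{[(2E)-3-methyl-7-(trimethylsilyl)hept-2-en-6-yn-1-yl]oxy}benzene | Cc1cccc(OC/C=C(\C)CCC#C[Si](C)(C)C)c1
A7 | alternative 3 | rac-5-methyl-2-[3-methyl-7-(trimethylsilyl)hept-1-en-6-yn-3-yl]phenol | Cc1ccc(C(C)(C=C)CCC#C[Si](C)(C)C)c(O)c1
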